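## Structural features

The target is a β-resorcylic acid: one benzene ring with the carboxyl group at C1, hydroxyl groups at C2 and C4, hydrogen at C3 and C5, and at C6 a single unbranched fifteen-carbon chain (C1' to C15') joined through the C6–C1' bond. The chain holds seven methylene groups (C1'–C7'), a Z alkene at C8'=C9', the only stereocentre at C10' (R, as an acetate) and an n-pentyl tail. That stereocentre has no stereogenic neighbour, but it is allylic, so its C–O bond can ionise or transpose under Brønsted or Lewis acid and under zerovalent palladium. The fragile groups are the secondary allylic acetate (lost to alkoxide or hydroxide), the Z alkene (open to halogen, hydrogenation and isomerisation) and the 2,4-dihydroxybenzoic acid, which decarboxylates in acid or on heating and whose hindered, hydrogen-bonded esters cannot be saponified beside an acetate. The real difficulty is twofold: the chain sits meta to both ring oxygens, where electrophilic substitution of a resorcinol does not reach, and the product needs exactly one O-acetyl group, on the aliphatic oxygen, while two phenols and a carboxylic acid stay free. The key step exploits the fact that at the 2,4-dioxocyclohexane oxidation level C6 is the β-carbon of an alk-3-en-2-one that supplies C3–C6, while C1 and C2 are the central carbon and one ester carbon of a malonate. C10' is taken from (R)-oct-1-yn-3-ol; no bond to it is made or broken and the priority order O > unsaturated carbon > pentyl > H never changes, so the R descriptor holds throughout. Carbon 1 of 8-bromooctan-1-ol ends as ring C6 and its other seven carbons as C1'–C7'.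

## Logic of the disconnections

23 ⇒ 22. The bond cut is the O–CH2 bond of the C1 ester, the reverse of a fluoride-triggered β-elimination. The free acid is unmasked last because the hindered salicylate ester cannot be hydrolysed beside the C10' acetate, and because the free acid is the species most prone to decarboxylation. The gain is that every earlier intermediate is a neutral, chromatographable ester. The demand is that fluoride fragments the silylethyl group faster than its basicity harms the acetate.

22 ⇒ 20 (through 21). The bond cut is the acyl C–O bond at C10'. A free aliphatic hydroxyl cannot be acetylated cleanly beside two phenols, so all three oxygens are acetylated to 21 and the two aryl esters are removed again in the same flask. The gain is that no phenol protecting group is carried through the synthesis. The demand is that aminolysis discriminates between aryl acetates, which have good leaving groups, and the secondary alkyl acetate.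

20 ⇒ 19. The bond cut is O–Si at C10'. The tert-butyldimethylsilyl ether is the group that takes C10' through acetylide, alkoxide and oxidant chemistry. The demand is a desilylation that leaves the silylethyl ester alone, which acidic fluoride meets.

19 ⇒ 16 (through 17 and 18). Two hydrogens are returned to C5 and C6, so the arene is recognised as the dehydro form of the cyclic β-diketone. A bromination–dehydrobromination would be the usual way forward, but it is not adopted here for three reasons:
- a bromide at C3 has no β-hydrogen and can leave only after tautomerisation or migration;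
- the sequence releases two equivalents of HBr beside an acid-labile allylic silyl ether;
- CuBr2 in the presence of bromide is itself an alkene-brominating system and would also attack the electron-rich product ring.

Instead the dione is locked as its bis-silyl cyclohexa-1,3-diene 17, and a quinone removes hydride from C6. The demand is that hydride is taken from ring C6, where the cation is stabilised by both silyloxy groups, and not from allylic C10'.

16 ⇒ 11 + 14 (through 15). The bonds cut are C1–C6 and C2–C3. This removes the ring entirely and leaves an enone and a malonate, so arene regiochemistry never arises and the chain fragment only has to end in a methyl enone. The demand is conjugate addition followed by acylation through the methyl-side enolate, in the presence of the Z-allylic silyl ether. The silylethyl ester is kept in 14 because it is the one ester that can later be removed without base, acid, hydrogen or palladium.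

14 ⇒ 12 + 13. Two ester C–O bonds are cut, so one molecule of 12 takes up two molecules of 13; a carbodiimide esterification suffices. The demand is only that both carboxyl groups are esterified, which two equivalents of alcohol and of coupling agent secure.

11 ⇒ 9 + 10. The bond cut is the C=C that becomes C5–C6. A stabilised ylide gives the E enone under neutral conditions, and the chain fragment is reduced to an aldehyde.

9 ⇒ 8 ⇒ 7. These are changes of oxidation level and protecting group only. The primary alcohol is carried as an acetal that is removed under conditions the secondary silyl ether tolerates, and it is oxidised no further than the aldehyde.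

7 ⇒ 6. The Z alkene is traced to an alkyne. Cis semi-hydrogenation fixes the geometry without any olefination at the stereocentre-bearing carbon.

6 ⇒ 2 + 4 (through 5). The bond cut is C7'–C8', an sp–sp3 bond made by alkylating an acetylide with a primary bromide. This divides the chain into two bought pieces. The demand is that substitution outruns elimination, which a dipolar cosolvent secures.

2 ⇒ 1 and 4 ⇒ 3. These are protections only, chosen so that each group leaves under conditions the other tolerates.

## Other disconnections considered

Alternative 1: The ring is cut at C1–C2 and C5–C6, so that C1 and C6 come from an alkyne and C2–C5 from a 1,3-dioxygenated cyclohexadiene.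
- Forward step: the silylethyl 2-ynoate A1, already carrying the finished Z-allylic acetate chain, would be heated with the diene A2. A [4+2] addition would be followed by cycloreversion of the bicyclo[2.2.2]octadiene, with loss of its gem-dimethyl two-carbon bridge as a C4 alkene. Desilylation on work-up would leave A3, which is the same compound as 22.
- In favour: the ring is born aromatic, and the acetate can be in place because the step is neutral. This is better than the chosen plan in the length of the endgame (one step after the key step against four) and in protecting-group economy. Regiochemistry follows from diene polarisation, the nucleophilic terminus C5 bonding to the β-carbon C6, which makes it the equal of the chosen plan on that point.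
- Against: a β-alkyl ynoate is a weak dienophile, so prolonged heating well above 100 °C is to be expected, and the finished chain must sit through it. The allylic acetate can undergo thermal [3,3] acyloxy shift, which would move oxygen to C8' and destroy both the stereocentre and the alkene position, or it can eliminate. A2 is hydrolytically labile and needed in excess. A1 is also no shorter to make than 11: the aldehyde carbon of 9 must be turned into a terminal alkyne, the alkyne carboxylated as its silylethyl ester, and the C10' silyl ether exchanged for the acetate, against a single olefination from 9 to 11.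
- Comparison: structurally Alternative 1 avoids sp3 ring centres and any dehydrogenation. Mechanistically both plans rely on inherent polarity. The chosen plan closes its ring at or below 60 °C with C10' as a robust silyl ether, whereas Alternative 1 exposes the final allylic acetate to its harshest step. Overall step counts should be close, with Alternative 1 perhaps one or two steps shorter if the cycloaddition performs.

Alternative 2: The cuts are C6–C1' and C1–carboxyl; no ring bond is made.
- Forward step: the fluoroarene A4 would be lithiated between fluorine and methoxyl by a hindered lithium amide and would lose lithium fluoride to give the aryne. The chain Grignard reagent A5 would add at the carbon that becomes C6, so that the aryl anion sits at C1 beside the inductively stabilising methoxyl. Carboxylation would give A6.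
- In favour: this is the most convergent plan. The ring is bought, there is no aromatisation, and the carboxyl arrives free. It is better than the chosen plan in convergence, its equal in regiochemical logic, and about its equal or slightly better in step count up to the key-step product.
- Against: A6 carries two aryl methyl ethers. Freeing them needs boron trihalides or hot thiolate, conditions that ionise the allylic C10'–O bond, endanger the Z alkene and cleave any acetate. The C2 ether is helped by the neighbouring carboxyl, but the C4 ether is not. A5 is not reachable from 8 itself, whose chain carries one methylene too many; the sequence of steps 1 to 5 would have to be run one carbon shorter and followed by bromination and magnesium insertion. The three-component trapping also needs excess A5 and an amide base that does not itself add to the aryne.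
- Comparison: the chosen plan is longer to the ring but delivers the phenols free under mild conditions. Alternative 2 is shorter to A6 but has no defensible path from A6 to 23, unless the methyl ethers are replaced by groups that survive a lithium amide yet leave under fluoride or mild acid, which would be a different plan.

Alternative 3: The cut is C1–C6 at the aromatic oxidation level, which unfolds the ring into a linear 3,5,7-triketo ester.
- Forward step: heating the diketo-dioxinone A7 with 13 would unmask an acyl ketene by retro-[4+2], and 13 would trap it as the triketo ester A8. A mild carbonate base would then add C1 to the C6 ketone in an aldol reaction, and weak acid would dehydrate to A9, which is the same compound as 19.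
- In favour: the ring forms at the correct oxidation level without any oxidant or transient ring stereocentre. This is better than the chosen plan at the ring-forming stage. Because it converges on 19, it shares steps 11 to 13 and is the chosen plan's equal in protecting groups and endgame.
- Against: A7 requires C-acylation of a keto-dioxinone dianion with an activated derivative of the chain carboxylic acid. That is one oxidation level above 9 and costs extra oxidation and activation steps and a large excess of strong amide base. The poly-β-carbonyl chains of A7 and A8 are prone to O-cyclisation to pyranones and to aldol closure in other modes, and they are awkward to purify.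
- Comparison: the aldol–dehydration is gentler than Michael–Claisen plus dehydrogenation, but 11 needs only an aldehyde and a stabilised ylide. What Alternative 3 saves at the aromatisation it spends in preparing A7, so overall step economy is about equal.

Key step: step 9

Remark: the chain length (seven methylenes between ring C6 and C8') and the R configuration at C10' were checked atom by atom for 11, 14 and 16 against the target and need no change. The acetal carbon of 4, 6 and 7 and the sp3 ring carbons of 15, 16 and 17 are left unassigned, because these mixtures disappear later. 16 is drawn as its triketo tautomer although it should exist largely as an enol.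

Step 1
Reactants: 1 (R)-oct-1-yn-3-ol
Product: 2 (R)-tert-butyldimethyl(oct-1-yn-3-yloxy)silane
Conditions: TBSCl, imidazole, DMF, 0 °C → rt
Reagents that add atoms: tert-butyldimethylsilyl chloride, CC(C)(C)[Si](C)(C)Cl
Why: Imidazole-promoted silylation of a secondary alcohol; only the O–H bond reacts, so the R centre is carried over unchanged, and the silyl ether is the group that later withstands acetylide, alkoxide and oxidant.

Step 2
Reactants: 3 8-bromooctan-1-ol
Product: 4 2-[(8-bromooctyl)oxy]tetrahydro-2H-pyran
Conditions: 3,4-dihydro-2H-pyran, PPTS (cat.), CH2Cl2, rt
Reagents that add atoms: 3,4-dihydro-2H-pyran, C1=COCCC1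
Why: Acid-catalysed addition of the alcohol to the enol ether (tetrahydropyranylation) removes the acidic O–H before the acetylide alkylation; the primary bromide is inert to these conditions.

Step 3
Reactants: 2 (R)-tert-butyldimethyl(oct-1-yn-3-yloxy)silane; 4 2-[(8-bromooctyl)oxy]tetrahydro-2H-pyran
Product: 6 2-{[(11R)-11-(tert-butyldimethylsilyloxy)hexadec-9-yn-1-yl]oxy}tetrahydro-2H-pyran, via lithium acetylide 5 (not isolated)
Conditions: n-BuLi, THF, −78 °C; then 4, DMPU, −78 °C → rt
Reagents that add atoms: none
Why: Deprotonation of the terminal alkyne and SN2 alkylation of the lithium acetylide by the primary bromide, accelerated by the dipolar cosolvent, forms C7'–C8'; the propargylic C–H is not removed under these conditions, so C10' is untouched.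

Step 4
Reactants: 6 2-{[(11R)-11-(tert-butyldimethylsilyloxy)hexadec-9-yn-1-yl]oxy}tetrahydro-2H-pyran
Product: 7 2-{[(9Z,11R)-11-(tert-butyldimethylsilyloxy)hexadec-9-en-1-yl]oxy}tetrahydro-2H-pyran
Conditions: H2 (1 atm), Pd on CaCO3 poisoned with Pb(OAc)2, quinoline, hexane/EtOAc, rt
Reagents that add atoms: none
Why: Syn delivery of hydrogen on poisoned palladium (cis semi-hydrogenation) sets the Z geometry of C8'=C9'; quinoline suppresses over-reduction, and the allylic C–O bond is not hydrogenolysed on this catalyst.

Step 5
Reactants: 7 2-{[(9Z,11R)-11-(tert-butyldimethylsilyloxy)hexadec-9-en-1-yl]oxy}tetrahydro-2H-pyran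
Product: 8 (9Z,11R)-11-(tert-butyldimethylsilyloxy)hexadec-9-en-1-ol
Conditions: PPTS (cat.), MeOH, 40 °C
Reagents that add atoms: none
Why: Acid-catalysed transacetalisation to methanol frees the primary alcohol; under this weak acid the hindered secondary silyl ether is cleaved far more slowly than the acetal.

Step 6
Reactants: 8 (9Z,11R)-11-(tert-butyldimethylsilyloxy)hexadec-9-en-1-ol
Product: 9 (9Z,11R)-11-(tert-butyldimethylsilyloxy)hexadec-9-enal
Conditions: PhI(OAc)2, TEMPO (cat.), CH2Cl2, rt
Reagents that add atoms: none
Why: Oxoammonium-mediated (TEMPO) oxidation with a hypervalent iodine co-oxidant stops at the aldehyde and touches neither the isolated Z alkene nor the silyl ether.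

Step 7
Reactants: 9 (9Z,11R)-11-(tert-butyldimethylsilyloxy)hexadec-9-enal; 10 1-(triphenylphosphoranylidene)propan-2-one
Product: 11 (3E,12Z,14R)-14-(tert-butyldimethylsilyloxy)nonadeca-3,12-dien-2-one
Conditions: toluene, 80 °C
Reagents that add atoms: none
Why: Wittig olefination with a stabilised acyl ylide gives the E enone under neutral conditions; the aldehyde carbon becomes the future ring C6, and the remote Z alkene is not affected.

Step 8
Reactants: 12 malonic acid; 13 2-(trimethylsilyl)ethanol
Product: 14 bis[2-(trimethylsilyl)ethyl] malonate
Conditions: 13 (2.1 equiv), DCC (2.1 equiv), MeCN, 0 °C → rt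
Reagents that add atoms: 2-(trimethylsilyl)ethanol (the second equivalent of 13), C[Si](C)(C)CCO
Why: Carbodiimide-mediated double esterification (Steglich type): each carboxyl group of the diacid is activated as its O-acylisourea and takes up one molecule of 13, so two equivalents of the alcohol and of DCC are consumed; it provides the malonate whose ester can later be removed by fluoride alone.

Step 9
Reactants: 11 (3E,12Z,14R)-14-(tert-butyldimethylsilyloxy)nonadeca-3,12-dien-2-one; 14 bis[2-(trimethylsilyl)ethyl] malonate
Product: 16 2-(trimethylsilyl)ethyl 6-[(8Z,10R)-10-(tert-butyldimethylsilyloxy)pentadec-8-en-1-yl]-2,4-dioxocyclohexane-1-carboxylate, via Michael adduct 15 (not isolated)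
Conditions: KOtBu, THF, 0 °C → 60 °C; then cold 1 M HCl
Reagents that add atoms: none
Why: KOtBu converts 14 into its soft, stabilised anion, which adds in conjugate fashion to the β-carbon of enone 11 and forms C1–C6, and proton transfer from the acidic malonate C–H leaves 15 as its malonate anion. On warming, the small equilibrium share of the methyl-side ketone enolate attacks one silylethyl ester carbonyl and forms C2–C3 in a Claisen (Dieckmann-type) condensation. The expelled alkoxide at once deprotonates the new β-diketone, and this stable enolate pulls the reversible steps forward. The closest known reaction type is the Michael–Claisen annulation of malonates with alk-3-en-2-ones to 6-alkyl-2,4-dioxocyclohexanecarboxylates. The ring closes in the 6-(enolendo)-exo-trig mode. The new sp3 centres C1 and C6 need no control: C1 is an epimerisable β-keto ester carbon, and both centres vanish on aromatisation. The step needs 1,4- over 1,2-addition, secured by the soft nucleophile and the reversibility of carbonyl addition, and closure through the methyl enolate, secured because the C5-side enolate could only close a four-membered ring. The Z-allylic silyl ether and the second silylethyl ester are inert to tert-butoxide in THF, and C10' is remote from all reacting centres.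

Step 10
Reactants: 16 2-(trimethylsilyl)ethyl 6-[(8Z,10R)-10-(tert-butyldimethylsilyloxy)pentadec-8-en-1-yl]-2,4-dioxocyclohexane-1-carboxylate
Product: 19 2-(trimethylsilyl)ethyl 6-[(8Z,10R)-10-(tert-butyldimethylsilyloxy)pentadec-8-en-1-yl]-2,4-dihydroxybenzoate, via bis-silyl dienol ether 17 (not isolated), via aryl bis-silyl ether 18 (not isolated)
Conditions: TMSOTf, Et3N, CH2Cl2, 0 °C; evaporate, pentane filtration; DDQ, 2,4,6-collidine, CH2Cl2, 0 °C → rt; then aq. citric acid, THF
Reagents that add atoms: none
Why: Double O-silylation locks the dione as the ester-conjugated cyclohexa-1,3-diene, and DDQ then removes hydride from the tertiary C6–H to a cation stabilised by both silyloxy groups, after which loss of the C5 proton gives the arene (quinone dehydrogenation of a cyclohexadiene and of silyl enol ethers). No halogen or strong acid is present, so the Z alkene and the allylic silyl ether are spared, and the aryl trimethylsilyl ethers hydrolyse on the mildly acidic work-up.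

Step 11
Reactants: 19 2-(trimethylsilyl)ethyl 6-[(8Z,10R)-10-(tert-butyldimethylsilyloxy)pentadec-8-en-1-yl]-2,4-dihydroxybenzoate
Product: 20 2-(trimethylsilyl)ethyl 2,4-dihydroxy-6-[(8Z,10R)-10-hydroxypentadec-8-en-1-yl]benzoate
Conditions: HF·pyridine, pyridine, THF, 0 °C → rt
Reagents that add atoms: none
Why: Buffered acidic fluoride cleaves the O–Si bond of the silyl ether, whereas the carbon-bound trimethylsilyl group of the ester needs unsolvated fluoride to fragment; the buffered medium does not ionise the allylic alcohol, so C10' keeps its configuration.

Step 12
Reactants: 20 2-(trimethylsilyl)ethyl 2,4-dihydroxy-6-[(8Z,10R)-10-hydroxypentadec-8-en-1-yl]benzoate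
Product: 22 2-(trimethylsilyl)ethyl 6-[(8Z,10R)-10-acetoxypentadec-8-en-1-yl]-2,4-dihydroxybenzoate, via triacetate 21 (not isolated)
Conditions: Ac2O, pyridine, DMAP (cat.), CH2Cl2, rt; evaporate; NH3 (7 M in MeOH), 0 °C
Reagents that add atoms: acetic anhydride, CC(=O)OC(C)=O
Why: Nucleophile-catalysed acetylation esterifies all three hydroxyls with retention at C10', and brief ammonolysis at 0 °C then removes only the two aryl acetates, whose phenoxide leaving groups make them far more reactive than the secondary alkyl acetate; the hindered salicylate ester is not attacked.

Step 13
Reactants: 22 2-(trimethylsilyl)ethyl 6-[(8Z,10R)-10-acetoxypentadec-8-en-1-yl]-2,4-dihydroxybenzoate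
Product: 23 6-[(8Z,10R)-10-acetoxypentadec-8-en-1-yl]-2,4-dihydroxybenzoic acid
Conditions: TBAF, THF, 0 °C → rt; then cold 0.5 M HCl
Reagents that add atoms: none
Why: Fluoride attacks silicon and the ester fragments by β-elimination to carboxylate, ethene and fluorosilane, a cleavage that does not involve the carbonyl group and therefore is not slowed by the hindered, hydrogen-bonded salicylate; the alkyl acetate is not a substrate for this fragmentation, and acidification at 0 °C avoids decarboxylation.

## Compound list

1 | (R)-oct-1-yn-3-ol | CCCCC[C@H](C#C)O | starting material
2 | (R)-tert-butyldimethyl(oct-1-yn-3-yloxy)silane | CCCCC[C@H](C#C)O[Si](C)(C)C(C)(C)C | intermediate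
3 | 8-bromooctan-1-ol | OCCCCCCCCBr | starting material
4 | 2-[(8-bromooctyl)oxy]tetrahydro-2H-pyran (acetal carbon unassigned) | BrCCCCCCCCOC1CCCCO1 | intermediate
5 | {(3R)-3-[(tert-butyldimethylsilyl)oxy]oct-1-yn-1-yl}lithium (lithium acetylide, not isolated) | CCCCC[C@H](C#C[Li])O[Si](C)(C)C(C)(C)C | intermediate
6 | 2-{[(11R)-11-(tert-butyldimethylsilyloxy)hexadec-9-yn-1-yl]oxy}tetrahydro-2H-pyran | CCCCC[C@H](C#CCCCCCCCCOC1CCCCO1)O[Si](C)(C)C(C)(C)C | intermediate
7 | 2-{[(9Z,11R)-11-(tert-butyldimethylsilyloxy)hexadec-9-en-1-yl]oxy}tetrahydro-2H-pyran | CCCCC[C@H](/C=C\CCCCCCCCOC1CCCCO1)O[Si](C)(C)C(C)(C)C | intermediate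
8 | (9Z,11R)-11-(tert-butyldimethylsilyloxy)hexadec-9-en-1-ol | CCCCC[C@H](/C=C\CCCCCCCCO)O[Si](C)(C)C(C)(C)C | intermediate
9 | (9Z,11R)-11-(tert-butyldimethylsilyloxy)hexadec-9-enal | CCCCC[C@H](/C=C\CCCCCCCC=O)O[Si](C)(C)C(C)(C)C | intermediate
10 | 1-(triphenylphosphoranylidene)propan-2-one | CC(=O)C=P(c1ccccc1)(c1ccccc1)c1ccccc1 | starting material
11 | (3E,12Z,14R)-14-(tert-butyldimethylsilyloxy)nonadeca-3,12-dien-2-one | CCCCC[C@H](/C=C\CCCCCCC/C=C/C(C)=O)O[Si](C)(C)C(C)(C)C | intermediate
12 | malonic acid | OC(=O)CC(=O)O | starting material
13 | 2-(trimethylsilyl)ethanol | C[Si](C)(C)CCO | starting material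
14 | bis[2-(trimethylsilyl)ethyl] malonate | C[Si](C)(C)CCOC(=O)CC(=O)OCC[Si](C)(C)C | intermediate
15 | bis[2-(trimethylsilyl)ethyl] 2-[(12Z,14R)-14-(tert-butyldimethylsilyloxy)-2-oxononadec-12-en-4-yl]malonate (Michael adduct, not isolated, C4 unassigned) | CCCCC[C@H](/C=C\CCCCCCCC(CC(C)=O)C(C(=O)OCC[Si](C)(C)C)C(=O)OCC[Si](C)(C)C)O[Si](C)(C)C(C)(C)C | intermediate
16 | 2-(trimethylsilyl)ethyl 6-[(8Z,10R)-10-(tert-butyldimethylsilyloxy)pentadec-8-en-1-yl]-2,4-dioxocyclohexane-1-carboxylate (ring centres unassigned) | CCCCC[C@H](/C=C\CCCCCCCC1CC(=O)CC(=O)C1C(=O)OCC[Si](C)(C)C)O[Si](C)(C)C(C)(C)C | intermediate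
17 | 2-(trimethylsilyl)ethyl 6-[(8Z,10R)-10-(tert-butyldimethylsilyloxy)pentadec-8-en-1-yl]-2,4-bis(trimethylsilyloxy)cyclohexa-1,3-diene-1-carboxylate (not isolated, C6 unassigned) | CCCCC[C@H](/C=C\CCCCCCCC1CC(O[Si](C)(C)C)=CC(O[Si](C)(C)C)=C1C(=O)OCC[Si](C)(C)C)O[Si](C)(C)C(C)(C)C | intermediate
18 | 2-(trimethylsilyl)ethyl 6-[(8Z,10R)-10-(tert-butyldimethylsilyloxy)pentadec-8-en-1-yl]-2,4-bis(trimethylsilyloxy)benzoate (not isolated) | CCCCC[C@H](/C=C\CCCCCCCc1cc(O[Si](C)(C)C)cc(O[Si](C)(C)C)c1C(=O)OCC[Si](C)(C)C)O[Si](C)(C)C(C)(C)C | intermediate
19 | 2-(trimethylsilyl)ethyl 6-[(8Z,10R)-10-(tert-butyldimethylsilyloxy)pentadec-8-en-1-yl]-2,4-dihydroxybenzoate | CCCCC[C@H](/C=C\CCCCCCCc1cc(O)cc(O)c1C(=O)OCC[Si](C)(C)C)O[Si](C)(C)C(C)(C)C | intermediate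
20 | 2-(trimethylsilyl)ethyl 2,4-dihydroxy-6-[(8Z,10R)-10-hydroxypentadec-8-en-1-yl]benzoate | CCCCC[C@H](/C=C\CCCCCCCc1cc(O)cc(O)c1C(=O)OCC[Si](C)(C)C)O | intermediate
21 | 2-(trimethylsilyl)ethyl 2,4-diacetoxy-6-[(8Z,10R)-10-acetoxypentadec-8-en-1-yl]benzoate (not isolated) | CCCCC[C@H](/C=C\CCCCCCCc1cc(OC(C)=O)cc(OC(C)=O)c1C(=O)OCC[Si](C)(C)C)OC(C)=O | intermediate
22 | 2-(trimethylsilyl)ethyl 6-[(8Z,10R)-10-acetoxypentadec-8-en-1-yl]-2,4-dihydroxybenzoate | CCCCC[C@H](/C=C\CCCCCCCc1cc(O)cc(O)c1C(=O)OCC[Si](C)(C)C)OC(C)=O | intermediate
23 | 6-[(8Z,10R)-10-acetoxypentadec-8-en-1-yl]-2,4-dihydroxybenzoic acid | CCCCC[C@H](/C=C\CCCCCCCc1cc(O)cc(O)c1C(=O)O)OC(C)=O | target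

## Step count and least certain steps

Total step count: 13. Longest linear sequence: 11 steps (steps 1, 3, 4, 5, 6, 7, 9, 10, 11, 12, 13).

Step 9 (key step). The most likely failure is stalling after the conjugate addition. In an aprotic medium the resting state is the malonate anion of 15, and ring closure has to pass through the minor methyl-side ketone enolate. Prolonged heating could then favour reversal of the conjugate addition or base-induced self-condensation of the enone. The fallback sets out from 11 and comes back at 16. 11 would be condensed with dimethyl malonate under NaOMe in boiling MeOH, the protic alkoxide medium in which proton shuttling to the methyl enolate is fast, to give methyl 6-[(8Z,10R)-10-(tert-butyldimethylsilyloxy)pentadec-8-en-1-yl]-2,4-dioxocyclohexane-1-carboxylate F1. The silyl ether tolerates methoxide. F1 is a β-keto ester with an enolisable C1–H, and it would be transesterified with 13 in toluene at reflux (DMAP cat., methanol distilled out) through its acyl ketene to return 16.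

Step 10. Three things could go wrong:
- incomplete second silylation, which leaves a mono-silyl enone that is inert to the quinone;
- cycloaddition or charge-transfer chemistry of DDQ with the electron-rich diene in place of hydride abstraction;
- competing hydride abstraction at allylic C10'.

The fallback sets out from 16 and comes back at 19. It is the halogenative aromatisation established for this ring class, run with the least aggressive halogen source. 16 would be treated with CuBr2 (two equivalents of divalent copper bromide, no bromide additive) in MeCN at 0 °C with propylene oxide as acid trap, to give 2-(trimethylsilyl)ethyl 3-bromo-6-[(8Z,10R)-10-(tert-butyldimethylsilyloxy)pentadec-8-en-1-yl]-2,4-dioxocyclohexane-1-carboxylate F2. On warming in DMF, F2 would lose HBr through its bis-enol, a cyclohexa-1,4-diene in which bromine at C3 and hydrogen at C6 stand in a 1,4-relationship, to give 19. It is the second choice because of the alkene, the acid released and possible ring bromination of 19.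

Step 13. The basicity of fluoride and of the phenoxides it generates may lead to loss or migration of the C10' acetate before the hindered ester has fragmented completely. The fallback sets out from 19 and comes back at 23; it changes the order so that fluoride never meets the acetate. 19 would be treated with excess TBAF to remove both silicon groups at once, giving 2,4-dihydroxy-6-[(8Z,10R)-10-hydroxypentadec-8-en-1-yl]benzoic acid F3. Acetylation with Ac2O and pyridine, followed by aqueous hydrolysis of the mixed anhydride, would give 2,4-diacetoxy-6-[(8Z,10R)-10-acetoxypentadec-8-en-1-yl]benzoic acid F4. Brief ammonolysis in MeOH at 0 °C would remove the two aryl acetates and deliver 23.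

Step 3. Competing E2 dehydrobromination of 4 by the basic acetylide, and incomplete substitution, are the likely problems. The fallback sets out from 1 and 4 and comes back at 6. Unprotected 1 would be converted with LiNH2 (2 equiv) in liquid NH3/THF into its O,C-dilithio derivative. In this classical medium the derivative alkylates at carbon with primary bromides, which would give (6R)-16-(tetrahydro-2H-pyran-2-yloxy)hexadec-7-yn-6-ol F5. Silylation of F5 with TBSCl and imidazole would give 6.

## Further compounds

F1 | step 9 | methyl 6-[(8Z,10R)-10-(tert-butyldimethylsilyloxy)pentadec-8-en-1-yl]-2,4-dioxocyclohexane-1-carboxylate | CCCCC[C@H](/C=C\CCCCCCCC1CC(=O)CC(=O)C1C(=O)OC)O[Si](C)(C)C(C)(C)C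
F2 | step 10 | 2-(trimethylsilyl)ethyl 3-bromo-6-[(8Z,10R)-10-(tert-butyldimethylsilyloxy)pentadec-8-en-1-yl]-2,4-dioxocyclohexane-1-carboxylate | CCCCC[C@H](/C=C\CCCCCCCC1CC(=O)C(Br)C(=O)C1C(=O)OCC[Si](C)(C)C)O[Si](C)(C)C(C)(C)C
F3 | step 13 | 2,4-dihydroxy-6-[(8Z,10R)-10-hydroxypentadec-8-en-1-yl]benzoic acid | CCCCC[C@H](/C=C\CCCCCCCc1cc(O)cc(O)c1C(=O)O)O
F4 | step 13 | 2,4-diacetoxy-6-[(8Z,10R)-10-acetoxypentadec-8-en-1-yl]benzoic acid | CCCCC[C@H](/C=C\CCCCCCCc1cc(OC(C)=O)cc(OC(C)=O)c1C(=O)O)OC(C)=O
F5 | step 3 | (6R)-16-(tetrahydro-2H-pyran-2-yloxy)hexadec-7-yn-6-ol | CCCCC[C@H](C#CCCCCCCCCOC1CCCCO1)O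
A1 | alternative 1 | 2-(trimethylsilyl)ethyl (11Z,13R)-13-acetoxyoctadec-11-en-2-ynoate | CCCCC[C@H](/C=C\CCCCCCCC#CC(=O)OCC[Si](C)(C)C)OC(C)=O
A2 | alternative 1 | 5,5-dimethyl-1,3-bis(trimethylsilyloxy)cyclohexa-1,3-diene | CC1(C)CC(O[Si](C)(C)C)=CC(O[Si](C)(C)C)=C1
A3 | alternative 1 | 2-(trimethylsilyl)ethyl 6-[(8Z,10R)-10-acetoxypentadec-8-en-1-yl]-2,4-dihydroxybenzoate | CCCCC[C@H](/C=C\CCCCCCCc1cc(O)cc(O)c1C(=O)OCC[Si](C)(C)C)OC(C)=O
A4 | alternative 2 | 1-fluoro-3,5-dimethoxybenzene | COc1cc(F)cc(OC)c1
A5 | alternative 2 | [(8Z,10R)-10-(tert-butyldimethylsilyloxy)pentadec-8-en-1-yl]magnesium bromide | CCCCC[C@H](/C=C\CCCCCCC[Mg]Br)O[Si](C)(C)C(C)(C)C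
A6 | alternative 2 | 2-[(8Z,10R)-10-(tert-butyldimethylsilyloxy)pentadec-8-en-1-yl]-4,6-dimethoxybenzoic acid | CCCCC[C@H](/C=C\CCCCCCCc1cc(OC)cc(OC)c1C(=O)O)O[Si](C)(C)C(C)(C)C
A7 | alternative 3 | 6-[(12Z,14R)-14-(tert-butyldimethylsilyloxy)-2,4-dioxononadec-12-en-1-yl]-2,2-dimethyl-4H-1,3-dioxin-4-one | CCCCC[C@H](/C=C\CCCCCCCC(=O)CC(=O)CC1=CC(=O)OC(C)(C)O1)O[Si](C)(C)C(C)(C)C
A8 | alternative 3 | 2-(trimethylsilyl)ethyl (15Z,17R)-17-(tert-butyldimethylsilyloxy)-3,5,7-trioxodocos-15-enoate | CCCCC[C@H](/C=C\CCCCCCCC(=O)CC(=O)CC(=O)CC(=O)OCC[Si](C)(C)C)O[Si](C)(C)C(C)(C)C
A9 | alternative 3 | 2-(trimethylsilyl)ethyl 6-[(8Z,10R)-10-(tert-butyldimethylsilyloxy)pentadec-8-en-1-yl]-2,4-dihydroxybenzoate | CCCCC[C@H](/C=C\CCCCCCCc1cc(O)cc(O)c1C(=O)OCC[Si](C)(C)C)O[Si](C)(C)C(C)(C)C
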